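**Retrosynthetic overview**

1. Feature: ring A (the cyclohexane C1–C6 of the lactone half: C1 isopropyl, C4 the carbinol carbon with the CH2O arm, C5 the carbon of the lactone carbonyl, C6 the carbon of the ring B alkene) and ring C (the cyclohexene of the acyl half) are one pattern, a 1-(oxymethyl)cyclohex-1-ene with a one-carbon arm at C3 and isopropyl at C4, trans; each is the adduct of a 1,3-disubstituted diene and an acrylate.
2. Last disconnections: the ester C–O bond between the C4 CH2O arm and the acrylic acid of the ring C half (carboxylate opening of a C4 spiro-epoxide), then the C=C bond of the seven-membered lactone (ring B) by ring-closing metathesis.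
3. Ring A: C5 and C4 from the ring alkene by [2,3]-Wittig–Still shift and hydroxyl-directed epoxidation; ring C half: Wittig olefination of the C3 aldehyde.
4. Both cyclohexenes come from the same catalytic enantioselective Diels–Alder reaction of diene 7 with trifluoroethyl acrylate 8, run once with each antipode of the catalyst. The catalyst sets the ester carbon and endo addition sets its neighbour. Ring A keeps the cis adduct and equilibrates C6 later at the aldehyde stage; ring C epimerises the ester carbon.
5. Order of ring formation: ring A (step 5), ring B (step 18), ring C (step 19); the halves are joined in step 30.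

Key step: step 5

Assumption: the catalyst from (R)-diphenylprolinol is taken to give the (1S) ester carbon of 28 and its antipode the (1R) ester carbon of 9; should the sense be the reverse, the two catalysts are exchanged and nothing else changes.

Abbreviations: PMB = 4-methoxybenzyl; TBS = tert-butyldimethylsilyl. Ring A locants C1–C6 as in line 1.

**Route**

Step 1
Reactants: 1 2-bromoprop-2-en-1-ol
Product: 2 tert-butyl[(2-bromoprop-2-en-1-yl)oxy]dimethylsilane
Conditions: TBSCl, imidazole, CH2Cl2, 0 °C to rt
Reagents that add atoms: tert-butyldimethylsilyl chloride, CC(C)(C)[Si](C)(C)Cl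
Why: Silyl ether formation on an unhindered primary alcohol; the TBS group is chosen because it lasts until the fluoride steps 9 and 31.

Step 2
Reactants: 3 4-methoxybenzyl alcohol; 4 propargyl bromide
Product: 5 PMB propargyl ether
Conditions: NaH, THF, 0 °C; then 4, Bu4NI (cat.), rt
Reagents that add atoms: none
Why: Williamson ether synthesis of a primary alkoxide with a reactive propargylic bromide.

Step 3
Reactants: 5 PMB propargyl ether
Product: 6 (E)-3-(PMB-oxy)prop-1-enylboronic acid pinacol ester
Conditions: pinacolborane, Cp2Zr(H)Cl (5 mol%), Et3N (5 mol%), neat, 60 °C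
Reagents that add atoms: pinacolborane, [H]B1OC(C)(C)C(C)(C)O1
Why: Zirconium-catalysed hydroboration of a terminal alkyne, a syn addition that places boron on the terminal carbon and gives only the (E)-alkenylboronate.

Step 4
Reactants: 2 2-bromoallyl TBS ether; 6 (E)-alkenylboronate
Product: 7 (E)-diene CH2=C(CH2OTBS)–CH=CH–CH2OPMB
Conditions: Pd(PPh3)4 (5 mol%), K3PO4, THF/H2O, 60 °C
Reagents that add atoms: none
Why: Suzuki–Miyaura coupling of an alkenyl bromide with an alkenylboronate, which keeps the (E) geometry and joins C2 of the diene to the boronate carbon.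

Step 5
Reactants: 7 (E)-diene; 8 2,2,2-trifluoroethyl acrylate
Product: 9 cis adduct 2,2,2-trifluoroethyl (1R,2S)-2-(PMB-oxymethyl)-4-(TBS-oxymethyl)cyclohex-3-ene-1-carboxylate
Conditions: (S)-3,3-diphenyl-1-(2-methylphenyl)hexahydropyrrolo[1,2-c][1,3,2]oxazaborole (20 mol%), HN(SO2CF3)2 (17 mol%), CH2Cl2, −40 to −20 °C
Reagents that add atoms: none
Why: The protonated oxazaborolidine binds the acrylate carbonyl and lowers its LUMO, and the diene adds in a concerted, suprafacial [4+2] cycloaddition; the closest known reaction type is the cationic-oxazaborolidine-catalysed Diels–Alder reaction of trifluoroethyl acrylate with acyclic dienes. Ring A closes by [4+2] cycloaddition, with the C1–C6 and C2–C3 bonds formed in the same step. C1, the ester carbon, is set by the catalyst, which shields one face of the bound acrylate; C6 follows from C1 through endo addition of the (E)-diene, which places the ester and the CH2OPMB arm cis. Regiochemistry (ester next to the CH2OPMB carbon) is secured by the two diene substituents, which both put the largest HOMO coefficient on the unsubstituted terminus. The step needs endo selectivity as well as face selectivity, because the exo (trans) adduct has the other configuration at C6; secondary overlap of the coordinated ester with the diene favours endo, and the minor trans isomer is removed by chromatography. The cis relationship is kept on purpose, since it crowds the lower face of the ring for the [2,3] shift of step 11.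

Step 6
Reactants: 9 cis trifluoroethyl ester
Product: 11 cis methyl ketone 1-[(1R,2S)-2-(PMB-oxymethyl)-4-(TBS-oxymethyl)cyclohex-3-en-1-yl]ethan-1-one, via Weinreb amide 10 (not isolated)
Conditions: MeNH(OMe)·HCl, iPrMgCl, THF, −20 °C; then MeMgBr, −20 to 0 °C; NH4Cl (aq), 0 °C
Reagents that add atoms: methylmagnesium bromide, C[Mg]Br
Why: Aminolysis of the activated ester by the magnesium amide and addition of MeMgBr to the chelating amide stop at the ketone (Weinreb ketone synthesis); no enolising base persists, so the cis relationship of step 5 should be kept, and any trans ketone is a separable diastereomer.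

Step 7
Reactants: 11 cis methyl ketone
Product: 12 cis isopropenyl compound (3S,4R)-3-(PMB-oxymethyl)-4-(prop-1-en-2-yl)-1-(TBS-oxymethyl)cyclohex-1-ene
Conditions: Cp2Ti(μ-Cl)(μ-CH2)AlMe2, pyridine (cat.), THF/toluene, −40 to 0 °C
Reagents that add atoms: titanium–aluminium methylidene reagent Cp2Ti(μ-Cl)(μ-CH2)AlMe2, C[Al](C)Cl.C=[Ti](C1C=CC=C1)C1C=CC=C1
Why: Carbonyl methylenation by a titanium methylidene ([2+2] addition to C=O and cycloreversion), chosen over a basic phosphorus ylide because it does not enolise the ketone and so should not epimerise C1.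

Step 8
Reactants: 12 cis isopropenyl compound
Product: 13 cis isopropyl compound (3R,4S)-3-(PMB-oxymethyl)-4-isopropyl-1-(TBS-oxymethyl)cyclohex-1-ene
Conditions: H2 (1 atm), RhCl(PPh3)3 (5 mol%), benzene/EtOH, rt
Reagents that add atoms: none
Why: Homogeneous hydrogenation, which reduces the 1,1-disubstituted alkene much faster than the trisubstituted ring alkene and does not cleave the PMB ether.

Step 9
Reactants: 13 cis isopropyl compound
Product: 14 allylic alcohol [(3R,4S)-3-(PMB-oxymethyl)-4-isopropylcyclohex-1-en-1-yl]methanol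
Conditions: Bu4NF, THF, 0 °C to rt
Reagents that add atoms: none
Why: Fluoride cleavage of the silyl ether; the PMB ether is inert to fluoride.

Step 10
Reactants: 14 allylic alcohol
Product: 15 stannylmethyl ether tributyl({[(3R,4S)-3-(PMB-oxymethyl)-4-isopropylcyclohex-1-en-1-yl]methoxy}methyl)stannane
Conditions: KH, THF, 0 °C; then Bu3SnCH2I, rt
Reagents that add atoms: tributyl(iodomethyl)stannane, CCCC[Sn](CCCC)(CCCC)CI
Why: Williamson etherification of the potassium alkoxide with a primary iodide, the usual entry to a Wittig–Still precursor.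

Step 11
Reactants: 15 stannylmethyl ether
Product: 17 homoallylic alcohol (C4 exocyclic methylene; C5 CH2OH trans to the C6 CH2OPMB arm and to isopropyl), via lithiomethyl ether 16 (not isolated)
Conditions: n-BuLi, THF, −78 °C
Reagents that add atoms: none
Why: Tin–lithium exchange and [2,3]-sigmatropic Wittig–Still rearrangement form the C5–CH2OH bond and move the alkene to C4=CH2; the lower face of C5 is blocked in both half-chair conformers (by the pseudoaxial C6 arm in one, by the axial isopropyl group in the other), so the new bond should form on the upper face, trans to both.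

Step 12
Reactants: 17 homoallylic alcohol
Product: 18 epoxy alcohol (C4 spiro-epoxide with oxygen cis to the C5 CH2OH arm)
Conditions: VO(acac)2 (5 mol%), t-BuOOH, CH2Cl2, 0 °C to rt
Reagents that add atoms: tert-butyl hydroperoxide, CC(C)(C)OO
Why: Hydroxyl-directed epoxidation of a homoallylic alcohol: the vanadate ester of the C5 CH2OH group delivers oxygen to the face of C4=CH2 on which it sits, which sets C4; the other face is in addition shielded by the axial C6 arm.

Step 13
Reactants: 18 epoxy alcohol
Product: 20 epoxy acid (C5 CO2H), via epoxy aldehyde 19 (not isolated)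
Conditions: 2,2,6,6-tetramethylpiperidin-1-oxyl (20 mol%), PhI(OAc)2, MeCN/pH 7 buffer, rt
Reagents that add atoms: water, O
Why: Nitroxyl-catalysed oxidation of the primary alcohol through the aldehyde hydrate to the acid, under buffered conditions that spare the epoxide and the PMB ether and do not enolise C5.

Step 14
Reactants: 20 epoxy acid
Product: 21 hydroxy acid (C6 CH2OH trans to C5 CO2H)
Conditions: DDQ, CH2Cl2/pH 7 buffer, 0 °C
Reagents that add atoms: none
Why: Oxidative cleavage of the PMB ether (hydride abstraction, hydrolysis of the oxocarbenium ion); the C6 arm and the C5 carboxyl are trans, so no lactone can form, and the alcohol is oxidised at once.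

Step 15
Reactants: 21 hydroxy acid
Product: 23 aldehyde acid (C6 CHO trans to isopropyl and cis to C5 CO2H; held as its cyclic hydroxylactone), via axial aldehyde 22 (not isolated)
Conditions: Dess–Martin periodinane, NaHCO3, CH2Cl2, 0 °C; crude, then DBU, CH2Cl2, rt
Reagents that add atoms: none
Why: Dess–Martin oxidation, then base-mediated epimerisation through the enol: the formyl group leaves the axial position (1,3-syn to the epoxide CH2) for the equatorial one, and the cis aldehyde acid is trapped as its cyclic hydroxylactone, so C6 should settle in the target configuration under thermodynamic control.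

Step 16
Reactants: 23 aldehyde acid
Product: 24 vinyl acid (C6 vinyl cis to C5 CO2H)
Conditions: Ph3PCH3Br, KN(SiMe3)2, THF, 0 °C; then 23, −78 to 0 °C
Reagents that add atoms: methyltriphenylphosphonium bromide, C[P+](c1ccccc1)(c1ccccc1)c1ccccc1.[Br-]
Why: Wittig methylenation; the first equivalent of ylide opens the hydroxylactone to the carboxylate aldehyde, and C6 is already the more stable epimer, so the basic ylide cannot erode it.

Step 17
Reactants: 24 vinyl acid; 25 tert-butyl 2-(bromomethyl)acrylate
Product: 26 diene ester (C5 carboxylate esterified with 2-(tert-butoxycarbonyl)allyl)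
Conditions: Cs2CO3, DMF, 0 °C to rt
Reagents that add atoms: none
Why: O-Alkylation of the caesium carboxylate by the allylic bromide (SN2 or SN2′ give the same ester); the carboxyl and the epoxide CH2 lie on opposite faces, so the epoxide is not opened within the molecule.

Step 18
Reactants: 26 diene ester
Product: 27 bicyclic lactone epoxide (rings A and B; tert-butyl ester on the ring B alkene)
Conditions: second-generation Grubbs catalyst (H2IMes)(PCy3)Cl2Ru=CHPh (10 mol%), toluene (2 mM), 80 °C
Reagents that add atoms: none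
Why: Ring-closing metathesis between the C6 vinyl group and the 1,1-disubstituted acrylate closes the seven-membered lactone; the ring allows only the alkene geometry with C6 and the CH2O group cis, which is the one required.

Step 19
Reactants: 7 (E)-diene; 8 2,2,2-trifluoroethyl acrylate
Product: 28 cis adduct 2,2,2-trifluoroethyl (1S,2R)-2-(PMB-oxymethyl)-4-(TBS-oxymethyl)cyclohex-3-ene-1-carboxylate
Conditions: (R)-3,3-diphenyl-1-(2-methylphenyl)hexahydropyrrolo[1,2-c][1,3,2]oxazaborole (20 mol%), HN(SO2CF3)2 (17 mol%), CH2Cl2, −40 to −20 °C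
Reagents that add atoms: none
Why: The Diels–Alder reaction of step 5 under the antipodal catalyst gives the mirror-image cis adduct; the trans (exo) isomer must be removed here, because epimerisation in step 20 would turn it into the enantiomer of 30.

Step 20
Reactants: 28 cis trifluoroethyl ester
Product: 30 trans methyl ester methyl (1R,2R)-2-(PMB-oxymethyl)-4-(TBS-oxymethyl)cyclohex-3-ene-1-carboxylate, via cis methyl ester 29 (not isolated)
Conditions: NaOMe, MeOH, 50 °C; AcOH quench
Reagents that add atoms: sodium methoxide, C[O-].[Na+]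
Why: Transesterification, then thermodynamic epimerisation of the ester α-carbon through the enolate to the diequatorial trans ester; the allylic carbon set in step 19 is not acidic and keeps its configuration.

Step 21
Reactants: 30 trans methyl ester
Product: 32 trans methyl ketone 1-[(1R,2R)-2-(PMB-oxymethyl)-4-(TBS-oxymethyl)cyclohex-3-en-1-yl]ethan-1-one, via Weinreb amide 31 (not isolated)
Conditions: MeNH(OMe)·HCl, iPrMgCl, THF, −20 °C; then MeMgBr, 0 °C
Reagents that add atoms: methylmagnesium bromide, C[Mg]Br
Why: Weinreb ketone synthesis as in step 6; the trans ketone is the stable epimer.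

Step 22
Reactants: 32 trans methyl ketone
Product: 33 trans isopropenyl compound (3R,4R)-3-(PMB-oxymethyl)-4-(prop-1-en-2-yl)-1-(TBS-oxymethyl)cyclohex-1-ene
Conditions: Ph3PCH3Br, KOt-Bu, THF, 0 °C to rt
Reagents that add atoms: methyltriphenylphosphonium bromide, C[P+](c1ccccc1)(c1ccccc1)c1ccccc1.[Br-]
Why: Wittig methylenation; the ketone is already the thermodynamic epimer, so the basic ylide is harmless here.

Step 23
Reactants: 33 trans isopropenyl compound
Product: 34 trans isopropyl compound (3S,4S)-3-(PMB-oxymethyl)-4-isopropyl-1-(TBS-oxymethyl)cyclohex-1-ene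
Conditions: H2 (1 atm), RhCl(PPh3)3 (5 mol%), benzene/EtOH, rt
Reagents that add atoms: none
Why: Selective homogeneous hydrogenation of the 1,1-disubstituted alkene, as in step 8.

Step 24
Reactants: 34 trans isopropyl compound
Product: 35 alcohol [(1S,6S)-6-isopropyl-3-(TBS-oxymethyl)cyclohex-2-en-1-yl]methanol
Conditions: DDQ, CH2Cl2/pH 7 buffer, 0 °C
Reagents that add atoms: none
Why: Oxidative cleavage of the PMB ether; the allylic silyl ether and the ring alkene are not touched.

Step 25
Reactants: 35 alcohol
Product: 36 aldehyde (1S,6S)-6-isopropyl-3-(TBS-oxymethyl)cyclohex-2-ene-1-carbaldehyde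
Conditions: Dess–Martin periodinane, NaHCO3, CH2Cl2, 0 °C; used at once
Reagents that add atoms: none
Why: Buffered Dess–Martin oxidation, mild enough to keep the β,γ-unsaturated aldehyde from epimerising or moving its double bond into conjugation.

Step 26
Reactants: 37 (2-bromoethoxy)(tert-butyl)dimethylsilane
Product: 38 [2-(TBS-oxy)ethyl]triphenylphosphonium bromide
Conditions: PPh3, MeCN, reflux
Reagents that add atoms: triphenylphosphine, c1ccc(cc1)P(c1ccccc1)c1ccccc1
Why: SN2 quaternisation of the phosphine by a primary bromide.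

Step 27
Reactants: 38 phosphonium bromide
Product: 41 allyl 3-(TBS-oxy)-2-(triphenylphosphoranylidene)propanoate, via silyloxyethylidene ylide 39 (not isolated), via acylphosphonium chloride 40 (not isolated)
Conditions: NaN(SiMe3)2 (1 equiv), THF, −78 °C; allyl chloroformate (1 equiv), −78 °C; NaN(SiMe3)2 (1 equiv), −78 to 0 °C
Reagents that add atoms: allyl chloroformate, C=CCOC(=O)Cl
Why: C-Acylation of a non-stabilised phosphorus ylide by a chloroformate and deprotonation of the acylphosphonium salt, the standard route to α-substituted ester-stabilised ylides; at −78 °C the β-silyloxy ylide should not lose silanolate.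

Step 28
Reactants: 36 aldehyde; 41 stabilised ylide
Product: 42 allyl (2E)-enoate (ring C trans to the ester group; both CH2OTBS groups in place)
Conditions: toluene, 80 °C
Reagents that add atoms: none
Why: Wittig olefination with an α-substituted ester-stabilised ylide under neutral conditions, which should give the (E)-enoate with the ring trans to the ester; the ylide is too weak a base to isomerise the aldehyde.

Step 29
Reactants: 42 allyl enoate
Product: 43 (2E)-enoic acid of the ring C half
Conditions: Pd(PPh3)4 (5 mol%), morpholine, THF, rt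
Reagents that add atoms: none
Why: Allyl ester cleavage through a π-allyl complex of zerovalent palladium with morpholine as allyl acceptor; the neutral conditions keep the silyl ethers and the doubly allylic C–H intact.

Step 30
Reactants: 27 bicyclic lactone epoxide; 43 enoic acid
Product: 44 protected target (tertiary hydroxyl free; two TBS ethers; tert-butyl ester)
Conditions: 43 (2 equiv), Cs2CO3 (0.5 equiv), DMF, 70 °C
Reagents that add atoms: none
Why: SN2 opening of the spiro-epoxide at its CH2 carbon by the caesium carboxylate, with the excess acid as proton source; the C4–O bond is not touched, so C4 keeps its configuration, and the acid is never activated as an acyl donor, so its enoate cannot deconjugate.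

Step 31
Reactants: 44 protected target
Product: 46 target CNP0361406.4, via silyl ester 45 (not isolated)
Conditions: Me3SiOSO2CF3, 2,6-lutidine, CH2Cl2, 0 °C; then HF·pyridine, pyridine, THF, 0 °C to rt
Reagents that add atoms: none
Why: Silyl triflate cleavage of the tert-butyl ester (loss of isobutene; the tertiary hydroxyl is silylated in passing), then fluoride removal of all silyl groups under mildly acidic conditions, which avoids strong protic acid on the allylic alcohols and basic fluoride on the lactone and the enoate.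

**Compound list**

1 | 2-bromoprop-2-en-1-ol | OCC(Br)=C | starting material
2 | tert-butyl[(2-bromoprop-2-en-1-yl)oxy]dimethylsilane | C=C(Br)CO[Si](C)(C)C(C)(C)C | intermediate
3 | 4-methoxybenzyl alcohol | COc1ccc(CO)cc1 | starting material
4 | propargyl bromide (3-bromoprop-1-yne) | C#CCBr | starting material
5 | 1-methoxy-4-[(prop-2-yn-1-yloxy)methyl]benzene | C#CCOCc1ccc(OC)cc1 | intermediate
6 | 2-[(E)-3-(4-methoxybenzyloxy)prop-1-en-1-yl]-4,4,5,5-tetramethyl-1,3,2-dioxaborolane | COc1ccc(COC/C=C/B2OC(C)(C)C(C)(C)O2)cc1 | intermediate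
7 | tert-butyl{[(3E)-5-(4-methoxybenzyloxy)-2-methylidenepent-3-en-1-yl]oxy}dimethylsilane | C=C(CO[Si](C)(C)C(C)(C)C)/C=C/COCc1ccc(OC)cc1 | intermediate
8 | 2,2,2-trifluoroethyl acrylate | C=CC(=O)OCC(F)(F)F | starting material
9 | 2,2,2-trifluoroethyl (1R,2S)-2-(PMB-oxymethyl)-4-(TBS-oxymethyl)cyclohex-3-ene-1-carboxylate (cis) | O=C(OCC(F)(F)F)[C@@H]1CCC(CO[Si](C)(C)C(C)(C)C)=C[C@@H]1COCc1ccc(OC)cc1 | intermediate
10 | (1R,2S)-N-methoxy-N-methyl-2-(PMB-oxymethyl)-4-(TBS-oxymethyl)cyclohex-3-ene-1-carboxamide (not isolated) | CON(C)C(=O)[C@@H]1CCC(CO[Si](C)(C)C(C)(C)C)=C[C@@H]1COCc1ccc(OC)cc1 | intermediate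
11 | 1-[(1R,2S)-2-(PMB-oxymethyl)-4-(TBS-oxymethyl)cyclohex-3-en-1-yl]ethan-1-one (cis) | CC(=O)[C@@H]1CCC(CO[Si](C)(C)C(C)(C)C)=C[C@@H]1COCc1ccc(OC)cc1 | intermediate
12 | (3S,4R)-3-(PMB-oxymethyl)-4-(prop-1-en-2-yl)-1-(TBS-oxymethyl)cyclohex-1-ene (cis) | C=C(C)[C@@H]1CCC(CO[Si](C)(C)C(C)(C)C)=C[C@@H]1COCc1ccc(OC)cc1 | intermediate
13 | (3R,4S)-3-(PMB-oxymethyl)-4-isopropyl-1-(TBS-oxymethyl)cyclohex-1-ene (cis) | CC(C)[C@@H]1CCC(CO[Si](C)(C)C(C)(C)C)=C[C@@H]1COCc1ccc(OC)cc1 | intermediate
14 | [(3R,4S)-3-(PMB-oxymethyl)-4-isopropylcyclohex-1-en-1-yl]methanol | CC(C)[C@@H]1CCC(CO)=C[C@@H]1COCc1ccc(OC)cc1 | intermediate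
15 | tributyl({[(3R,4S)-3-(PMB-oxymethyl)-4-isopropylcyclohex-1-en-1-yl]methoxy}methyl)stannane | CC(C)[C@@H]1CCC(COC[Sn](CCCC)(CCCC)CCCC)=C[C@@H]1COCc1ccc(OC)cc1 | intermediate
16 | lithiomethyl ether of 14 (not isolated) | CC(C)[C@@H]1CCC(COC[Li])=C[C@@H]1COCc1ccc(OC)cc1 | intermediate
17 | ring A homoallylic alcohol: C4 exocyclic methylene, C5 CH2OH, C6 CH2OPMB, C1 isopropyl; C5 arm trans to the C6 arm and to isopropyl | CC(C)[C@@H]1CCC(=C)[C@@H](CO)[C@@H]1COCc1ccc(OC)cc1 | intermediate
18 | C4 spiro-epoxide of 17, oxirane oxygen cis to the C5 CH2OH arm | CC(C)[C@@H]1CC[C@]2(CO2)[C@@H](CO)[C@@H]1COCc1ccc(OC)cc1 | intermediate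
19 | C5 aldehyde of 18 (not isolated) | CC(C)[C@@H]1CC[C@]2(CO2)[C@@H](C=O)[C@@H]1COCc1ccc(OC)cc1 | intermediate
20 | C5 carboxylic acid of 18 (epoxy acid) | CC(C)[C@@H]1CC[C@]2(CO2)[C@@H](C(=O)O)[C@@H]1COCc1ccc(OC)cc1 | intermediate
21 | epoxy hydroxy acid: C6 CH2OH trans to C5 CO2H and cis to isopropyl | CC(C)[C@@H]1CC[C@]2(CO2)[C@@H](C(=O)O)[C@@H]1CO | intermediate
22 | epoxy aldehyde acid with C6 CHO cis to isopropyl (not isolated) | CC(C)[C@@H]1CC[C@]2(CO2)[C@@H](C(=O)O)[C@@H]1C=O | intermediate
23 | epoxy aldehyde acid with C6 CHO trans to isopropyl and cis to C5 CO2H (drawn open; held as the cyclic hydroxylactone) | CC(C)[C@@H]1CC[C@]2(CO2)[C@@H](C(=O)O)[C@H]1C=O | intermediate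
24 | epoxy vinyl acid: C6 vinyl cis to C5 CO2H | CC(C)[C@@H]1CC[C@]2(CO2)[C@@H](C(=O)O)[C@H]1C=C | intermediate
25 | tert-butyl 2-(bromomethyl)acrylate | C=C(CBr)C(=O)OC(C)(C)C | starting material
26 | 2-(tert-butoxycarbonyl)allyl ester of 24 | CC(C)[C@@H]1CC[C@]2(CO2)[C@@H](C(=O)OCC(=C)C(=O)OC(C)(C)C)[C@H]1C=C | intermediate
27 | bicyclic lactone epoxide: ring A cis-fused to the seven-membered lactone (tert-butyl ester on its alkene), C4 spiro-epoxide | CC(C)[C@@H]1CC[C@]3(CO3)[C@H]2C(=O)OCC(C(=O)OC(C)(C)C)=C[C@@H]12 | intermediate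
28 | 2,2,2-trifluoroethyl (1S,2R)-2-(PMB-oxymethyl)-4-(TBS-oxymethyl)cyclohex-3-ene-1-carboxylate (cis; enantiomer of 9) | O=C(OCC(F)(F)F)[C@H]1CCC(CO[Si](C)(C)C(C)(C)C)=C[C@H]1COCc1ccc(OC)cc1 | intermediate
29 | methyl (1S,2R)-2-(PMB-oxymethyl)-4-(TBS-oxymethyl)cyclohex-3-ene-1-carboxylate (cis; not isolated) | COC(=O)[C@H]1CCC(CO[Si](C)(C)C(C)(C)C)=C[C@H]1COCc1ccc(OC)cc1 | intermediate
30 | methyl (1R,2R)-2-(PMB-oxymethyl)-4-(TBS-oxymethyl)cyclohex-3-ene-1-carboxylate (trans) | COC(=O)[C@@H]1CCC(CO[Si](C)(C)C(C)(C)C)=C[C@H]1COCc1ccc(OC)cc1 | intermediate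
31 | (1R,2R)-N-methoxy-N-methyl-2-(PMB-oxymethyl)-4-(TBS-oxymethyl)cyclohex-3-ene-1-carboxamide (not isolated) | CON(C)C(=O)[C@@H]1CCC(CO[Si](C)(C)C(C)(C)C)=C[C@H]1COCc1ccc(OC)cc1 | intermediate
32 | 1-[(1R,2R)-2-(PMB-oxymethyl)-4-(TBS-oxymethyl)cyclohex-3-en-1-yl]ethan-1-one (trans) | CC(=O)[C@@H]1CCC(CO[Si](C)(C)C(C)(C)C)=C[C@H]1COCc1ccc(OC)cc1 | intermediate
33 | (3R,4R)-3-(PMB-oxymethyl)-4-(prop-1-en-2-yl)-1-(TBS-oxymethyl)cyclohex-1-ene (trans) | C=C(C)[C@@H]1CCC(CO[Si](C)(C)C(C)(C)C)=C[C@H]1COCc1ccc(OC)cc1 | intermediate
34 | (3S,4S)-3-(PMB-oxymethyl)-4-isopropyl-1-(TBS-oxymethyl)cyclohex-1-ene (trans) | CC(C)[C@@H]1CCC(CO[Si](C)(C)C(C)(C)C)=C[C@H]1COCc1ccc(OC)cc1 | intermediate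
35 | [(1S,6S)-6-isopropyl-3-(TBS-oxymethyl)cyclohex-2-en-1-yl]methanol | CC(C)[C@@H]1CCC(CO[Si](C)(C)C(C)(C)C)=C[C@H]1CO | intermediate
36 | (1S,6S)-6-isopropyl-3-(TBS-oxymethyl)cyclohex-2-ene-1-carbaldehyde | CC(C)[C@@H]1CCC(CO[Si](C)(C)C(C)(C)C)=C[C@H]1C=O | intermediate
37 | (2-bromoethoxy)(tert-butyl)dimethylsilane | BrCCO[Si](C)(C)C(C)(C)C | starting material
38 | [2-(TBS-oxy)ethyl]triphenylphosphonium bromide | [Br-].CC(C)(C)[Si](C)(C)OCC[P+](c1ccccc1)(c1ccccc1)c1ccccc1 | intermediate
39 | [2-(TBS-oxy)ethylidene]triphenylphosphorane (not isolated) | CC(C)(C)[Si](C)(C)OCC=P(c1ccccc1)(c1ccccc1)c1ccccc1 | intermediate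
40 | [1-(allyloxycarbonyl)-2-(TBS-oxy)ethyl]triphenylphosphonium chloride (not isolated) | [Cl-].C=CCOC(=O)C(CO[Si](C)(C)C(C)(C)C)[P+](c1ccccc1)(c1ccccc1)c1ccccc1 | intermediate
41 | allyl 3-(TBS-oxy)-2-(triphenylphosphoranylidene)propanoate | C=CCOC(=O)C(CO[Si](C)(C)C(C)(C)C)=P(c1ccccc1)(c1ccccc1)c1ccccc1 | intermediate
42 | allyl (2E)-2-(TBS-oxymethyl)-3-[trans-6-isopropyl-3-(TBS-oxymethyl)cyclohex-2-en-1-yl]prop-2-enoate, ring configuration as in 36 | CC(C)[C@@H]1CCC(CO[Si](C)(C)C(C)(C)C)=C[C@H]1/C=C(CO[Si](C)(C)C(C)(C)C)/C(=O)OCC=C | intermediate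
43 | (2E)-2-(TBS-oxymethyl)-3-[trans-6-isopropyl-3-(TBS-oxymethyl)cyclohex-2-en-1-yl]prop-2-enoic acid, ring configuration as in 36 | CC(C)[C@@H]1CCC(CO[Si](C)(C)C(C)(C)C)=C[C@H]1/C=C(CO[Si](C)(C)C(C)(C)C)/C(=O)O | intermediate
44 | protected target: both primary hydroxyls as TBS ethers, ring B carboxyl as tert-butyl ester, C4 hydroxyl free | CC(C)[C@@H]1CC[C@](O)(COC(=O)/C(=C/[C@@H]2C=C(CO[Si](C)(C)C(C)(C)C)CC[C@H]2C(C)C)CO[Si](C)(C)C(C)(C)C)[C@H]2C(=O)OCC(C(=O)OC(C)(C)C)=C[C@@H]12 | intermediate
45 | trimethylsilyl ester of the ring B acid with the C4 hydroxyl as trimethylsilyl ether and both TBS ethers in place (not isolated) | CC(C)[C@@H]1CC[C@](O[Si](C)(C)C)(COC(=O)/C(=C/[C@@H]2C=C(CO[Si](C)(C)C(C)(C)C)CC[C@H]2C(C)C)CO[Si](C)(C)C(C)(C)C)[C@H]2C(=O)OCC(C(=O)O[Si](C)(C)C)=C[C@@H]12 | intermediate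
46 | CNP0361406.4 | CC(C)[C@@H]1CC[C@](O)(COC(=O)/C(=C/[C@@H]2C=C(CO)CC[C@H]2C(C)C)CO)[C@H]2C(=O)OCC(C(=O)O)=C[C@@H]12 | target

**Step count**

Total: 31 steps. Longest linear sequence: 19 steps (2, 3, 4, 5 to 18, 30, 31).

**Steps most likely to fail**

Step 30. The hindered, weakly nucleophilic carboxylate of 43 may open the axial CH2 of the spiro-epoxide too slowly, so that at the temperature needed the tertiary alkoxide transacylates or the enoate isomerises. The fallback transfers the acyl group to a preformed diol instead of alkylating the carboxylate. It sets out from 27: the epoxide is opened with the small nucleophile HCO2Cs (DMF, 60 °C) to the hydroxy formate F1. The formate is removed with KHCO3 in MeOH at 0 °C, under which the lactone and the tert-butyl ester should survive, to give the diol F2. Acid 43 is turned into its mixed anhydride (2,4,6-trichlorobenzoyl chloride, Et3N, toluene) and coupled with the primary hydroxyl of F2 in the presence of 4-(dimethylamino)pyridine (Yamaguchi esterification; the tertiary hydroxyl should not react). This returns to the route at 44.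

Step 5 (and its repeat, step 19). The ether oxygens of 7 may compete with the acrylate for the cationic boron, so that turnover stalls and an uncatalysed background cycloaddition erodes enantio- and endo selectivity. The fallback takes the absolute configuration from a separation instead of from the catalyst. It sets out from 7 and 8: the cycloaddition is run with a stoichiometric achiral Lewis acid (Me2AlCl, CH2Cl2, −78 °C), which should still give the cis adduct, now as the racemate. The enantiomers are separated by preparative chromatography on a chiral stationary phase. Both antipodes are needed, so nothing is discarded, and the route is re-entered at 9 and at 28; no compound outside the list is made (F0).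

Step 18. The ruthenium carbene at the hindered C6 vinyl group may close only slowly onto the electron-poor 1,1-disubstituted acrylate, so that dimerisation through the vinyl group or catalyst decay wins. The fallback builds the ring B alkene by olefination and closes the ring by lactonisation. It sets out from 23, with 38 as the phosphorus source: ylide 39 is generated from 38 as in step 27 and acylated with di-tert-butyl dicarbonate to give the tert-butyl ester ylide F3. Aldehyde acid 23, as its triethylammonium salt (ring-opened form), is olefinated with F3 in toluene at 80 °C to the (E)-enoate acid F4. Bu4NF removes the silyl group to give the hydroxy acid F5. Lactonisation (2,4,6-trichlorobenzoyl chloride, Et3N; then 4-(dimethylamino)pyridine, high dilution) closes ring B and returns to the route at 27; the (E) geometry from the stabilised ylide is the one that can lactonise.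

Further compounds
F0 | step 5 | none | none
F1 | step 30 | hydroxy formate: 27 with the epoxide opened to C4 hydroxyl and C4 CH2O formate | CC(C)[C@@H]1CC[C@](O)(COC=O)[C@H]2C(=O)OCC(C(=O)OC(C)(C)C)=C[C@@H]12
F2 | step 30 | diol: 27 with the epoxide opened to C4 hydroxyl and C4 CH2OH | CC(C)[C@@H]1CC[C@](O)(CO)[C@H]2C(=O)OCC(C(=O)OC(C)(C)C)=C[C@@H]12
F3 | step 18 | tert-butyl 3-(TBS-oxy)-2-(triphenylphosphoranylidene)propanoate | CC(C)(C)OC(=O)C(CO[Si](C)(C)C(C)(C)C)=P(c1ccccc1)(c1ccccc1)c1ccccc1
F4 | step 18 | (E)-enoate acid: 23 with the C6 formyl group converted into CH=C(CH2OTBS)CO2t-Bu, ring trans to the ester | CC(C)[C@@H]1CC[C@]2(CO2)[C@@H](C(=O)O)[C@H]1/C=C(CO[Si](C)(C)C(C)(C)C)/C(=O)OC(C)(C)C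
F5 | step 18 | hydroxy acid: F4 without the silyl group | CC(C)[C@@H]1CC[C@]2(CO2)[C@@H](C(=O)O)[C@H]1/C=C(CO)/C(=O)OC(C)(C)C
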